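Count the amounts by what is left, not by what is made: the fraction left is substrate plus open intermediate, the part of the charge not yet target.

| setting | birch | elm | theta | delta |
|---|---|---|---|---|
| substrate | 0.75 M | 3 M | 1.5 M | 1.5 M |
| gas | 200 mM (held) | 200 mM (held) | 200 mM (held) | 200 mM (held) |
| remark | run made earlier | run made earlier |  |  |
| time |  |  | 5.0 d | 10 d |

| run | time / d | target / % | substrate / % | open intermediate / % |
|---|---|---|---|---|
| birch | 0.625 | 0 | 66 | 28 |
| birch | 1.25 | 1 | 68 | 33 |
| birch | 1.67 | 1 | 67 | 32 |
| birch | 2.50 | 8 | 60 | 29 |
| birch | 3.00 | 12 | 60 | 27 |
| birch | 4.00 | 19 | 55 | 25 |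
| elm | 0.625 | 0 | 67 | 34 |
| elm | 1.25 | 3 | 65 | 36 |
| elm | 1.67 | 2 | 67 | 28 |
| elm | 2.50 | 4 | 68 | 28 |
| elm | 3.00 | 4 | 63 | 27 |
| elm | 4.00 | 6 | 63 | 29 |

(standard deviation of a reading: 2 percentage points)

- at the start none of the gas is in solution
- a reading or a percentage of target counts all its forms, free or not

1. which of these there is most of at the end, counted by the substrate in it, theta (substrate / open intermediate / target)
2. which of these there is most of at the end, counted by the substrate in it, delta (substrate / open intermediate / target)
3. amount of the one of these that there is most of at the end, in percent of the substrate charged, theta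
4. amount of the one of these that there is most of at the end, in percent of the substrate charged, delta

- The fast time is the settling of substrate with open intermediate, a pre-equilibrium. In birch and elm the pair already stands near its later split at the first reading, 0.625 d.
- The slow time is the emptying time, the charge divided by the rate at which target appears, as with a tank on a steady outflow. Birch reads 0.0579 M d⁻¹ and elm reads 0.0533 M d⁻¹, with 4.00 times the charge, so the outflow looks zero order.
- Their mean, 0.0556 M d⁻¹, set against the charge of 1.5 M, gives an emptying time of 27.0 d, an estimate from these readings.
- Settling is far shorter than emptying, so the pair keeps its split while it drains. The last readings of both runs give substrate 68.6% of the fraction left.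
- Substrate is then that share of the fraction left, and target is the remainder of the charge. Target passes substrate once the fraction left falls below the crossing fraction, one over one plus the share: 59.3%.
- My own reckoning starts the outflow near 1.67 d. It gives theta a fraction left of 87.6%, which makes substrate 60.1%. It gives delta 69.1%, above the crossing fraction, with substrate on top at 47.4%.
- The forecast names substrate at 60% for theta, close to mine, and substrate at 49% for delta, a little above mine. It too reads a steady outflow, with rates of its own: “Target formation looks roughly zero order in absolute terms.”
- Theta ends with substrate on top at 55.1%, and delta ends with target on top at 47.6%.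

    substrate ⇌ open intermediate (K = 0.460, k = 0.130 h⁻¹)
    partner → second intermediate (k = 0.0240 h⁻¹)
    open intermediate + second intermediate → target (k = 0.0590 L mol⁻¹ h⁻¹)
    gas ⇌ partner, rate k4*(csat - [partner]) (kL = 0.130 h⁻¹)
    crystals ⇌ target, rate k5*(cs5 - [target]) while solid is left; crystals form when [target] > cs5 (solubility = 0.140 M, k = 8.50 h⁻¹)

- Delta makes target at 0.0602 M d⁻¹ over its first 5.0 d and at 0.0828 M d⁻¹ over the rest, which is faster. Its fraction left ends at 52.4%, below the crossing fraction 59.3%, while theta's 79.9% stands above it. Theta read at 8.00 d still has 63.2% left, with substrate 43.7% over target 36.8%. Read at 12.0 d, it has 42.1% left, and target leads at 57.9%.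

(The runs stem from a simulated flask for substances that don't exist; noise was put on by code.)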